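Readings and results come from a simulation with made-up constants; scatter was added.

At 10 min we are to read E in the flask whose first minutes are the green run, and choose what to do next.

in all of them: temperature 25 °C

| flask | J | X | L | G | remark | time |
|---|---|---|---|---|---|---|
| green | 5 mM | 5 mM | 10 mM | 10 µM | the very flask that is asked about, followed so far |  |
| ochre | 5 mM | 5 mM | 10 mM | 20 µM | run made earlier |  |
| flask | 5.0 mM | 5.0 mM | 10.0 mM | 10 µM |  | 10 min |

- green (time / min: E / %): 0.333: 11.0; 1.00: 26.9; 1.50: 30.9; 2.50: 33.1; 4.00: 39.3; 5.00: 39.6; 6.00: 40.1
- ochre (time / min: E / %): 1.00: 25.3; 2.00: 32.4; 3.00: 37.3; 4.00: 40.2; 5.00: 42.1; 6.00: 39.3; 8.00: 41.4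

(each reading ± 1 percentage point)

- E, in percent of the J and X together first charged, at 10 min
- which option adds most E ("none" when 2 percentage points or less is all one gets) (eta / theta / delta / alpha / epsilon / none)
- E present, with what was taken out counted in, in percent of the J and X together first charged, after eta
- E present, with what was taken out counted in, in percent of the J and X together first charged, after theta

- eta: at 10 min take out 90% of the E then present, then wait 10 min
- theta: change nothing and wait 10 min more
- delta: at 10 min add G, 100% of the amount charged, then wait 10 min
- alpha: at 10 min raise the temperature by 10 K, then wait 10 min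
- epsilon: at 10 min add L, 50.0% of the amount charged, then wait 10 min

- L is single-handed; J and X are mirror images of each other, charged as a racemate, each of them at the stated concentration
- E that was removed still counts
- additions bring no volume worth counting
- the earlier runs do not show what temperature does; that part of a forecast is a guess
- the handed part of L does not stay in what it makes, so the products of the two hands are mirror images too

We reckon with the rate of E, taken as proportional to [J][L], and work in powers of ten.

1. Green starts at 0.330 /min, as a share of the J and X charged. Around 5.00 min it reads 0.00400 /min, a loss of 1.92 powers of ten. That late rise of 0.8 percentage points lies within the scatter of 1 point, so what follows is a rough reading.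

2. If each E took one J and one L, the fall of [J] pays 0.682 powers and the fall of [L] pays 0.219.

3. That leaves 1.02 powers unpaid, more than either. Spread over the time between the two rates, this gives 0.210 /min: the unpaid slowing, meaning the powers lost per minute beyond what making E consumes.

4. Ochre, with twice the G, reads 40.2% at 4.00 min against 39.3% in green. So we book the unpaid slowing on free L, though the readings cannot prove it, since a back reaction also slows a rate.

5. The remaining rate then lasts 2.07 min. Our reckoning gives 40.4% at 10 min, and waiting adds 0.074 points, as does taking out E. Fresh L restarts the rate at 0.0316 /min, which is worth 6.5 points. Heating is a guess. We choose epsilon.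

6. The forecast parts from us on the option: 40.5%, best eta, 45.5% after eta, 40.6% after theta, on the ground that “The likeliest cause is an equilibrium ceiling”.

The flask gives 40.3%, best epsilon with 7.9 points, 40.4% after eta and 40.4% after theta.

    L + J → E (k = 1.60 /M/s, Ea = 42.0 kJ/mol)
    L + X → Z (k = 0.0260 /M/s, Ea = 52.0 kJ/mol)
    J + G ⇌ X + G, rate k3*[G]*[J] forward; the back reaction follows from the equilibrium constant (k = 580 /M/s, Ea = 47.0 kJ/mol)
    G → Q (k = 0.0300 /s, Ea = 77.0 kJ/mol)
    L → D (k = 0.00620 /s, Ea = 81.0 kJ/mol)
    (constants at 25 °C)

One reason for what epsilon adds is the loss of L to D: with that loss taken away, the addition falls from 7.9 points to 0.34 points. Read as the fall of free L, the limiting reagent, 0.210 /min takes the 5.49% at 5.00 min to 0.491% by 10 min, and the flask holds 0.452%. In the neighbour flask with 40 mM of L, the same 0.210 /min over 10 min leaves 0.799% of the L charged, and that flask holds 1.90%, with E at 55.5%.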